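Count the target against the partner charged, not against the starting material.

| setting | larch | maple | flask |
|---|---|---|---|
| starting material | 0.20 M | 0.20 M | 0.20 M |
| partner | 0.50 equiv | 0.50 equiv | 0.500 equiv |
| second substrate | 0.20 equiv | 0.30 equiv | 0.200 equiv |
| remark | the very flask that is asked about, followed so far | run made earlier |  |
| time |  |  | 50 min |

larch run (percent of the starting material charged)

| time / min | target / % | starting material / % |
|---|---|---|
| 2.50 | 23.2 | 62.4 |
| 8.00 | 24.1 | 62.2 |
| 15.0 | 25.4 | 59.7 |
| 20.0 | 25.9 | 60.9 |
| 30.0 | 25.1 | 60.3 |
| 40.0 | 25.0 | 59.9 |
| 50.0 | 25.6 | 59.8 |

maple run (percent of the starting material charged)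

| time / s | target / % | starting material / % |
|---|---|---|
| 15.0 | 12.1 | 81.1 |
| 30.0 | 17.1 | 72.7 |
| 50.0 | 19.9 | 68.1 |
| 60.0 | 21.3 | 63.2 |
| 80.0 | 21.1 | 63.0 |
| 90.0 | 22.6 | 61.8 |
| 120 | 22.6 | 60.0 |

(scatter of a reading: 1 percentage point)

- what is taken out of target is counted as made
- the numbers in the tables scatter by 1 percentage point (one standard deviation)
- additions bring no volume worth counting

- ochre: at 50 min add starting material, 50.0 % of the amount charged, then wait 50 min
- red: change nothing and wait 50 min more
- blue: at 50 min take out 90 % of the target then present, then wait 50 min
- teal: at 50 min add partner, 100 % of the amount charged, then wait 50 min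

- target, in percent of the starting material first charged, at 50 min
- the remedy with the largest gain of target, or "none" below 2 percentage points (ochre / red / blue / teal / none)
- target present, with what was taken out counted in, in percent of the starting material first charged, after blue
- target present, with what was taken out counted in, in percent of the starting material first charged, after teal

The larch readings level off and show 59.8 % of the starting material at 50.0 min. The working assumption is that partner is the limiting reagent, used one to one. The late larch readings of target average 25.2 %, so this reckoning puts "now" there.

Partner yield = target on the plateau / partner charged = 25.2 % / 0.50 equiv = 50.5 %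

This partner yield is the share of the charged partner that stands as target. Each setting is now taken in turn.

Time: red adds no partner, so the reckoning gives no gain. Larch reads 25.9 % at 20.0 min and 25.6 % at 50.0 min, a gap inside the scatter of 1 percentage point.

Starting material: ochre adds 50.0 % of the charge but no partner, so the reckoning again gives no gain.

Taking out target: blue brings no partner either, so the reckoning keeps the total at 25.2 %.

Partner: teal adds a fresh dose, and the same yield is applied to it.

Target after teal = 25.2 % + 50.5 % × 100 % × 0.500 equiv = 50.5 %

So this reckoning chooses teal.

The forecast has 25.3 %, teal, 33 % after blue and 44 % after teal, lower than this reckoning for teal, and it says “teal is best either way”.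

The flask gives 26.2 % and teal, with gains of 1.3 points for ochre, 1.1 points for red, 3.6 points for blue and 27 points for teal. Blue reaches 29.7 % against the reckoned 25.2 %, and teal reaches 52.9 % against the reckoned 50.5 %.

    starting material + partner → target (k = 0.138 M⁻¹ s⁻¹)
    starting material + second substrate → cross product (k = 0.114 M⁻¹ s⁻¹)
    partner ⇌ dormant form (K = 56.0, k = 0.00654 s⁻¹)
    second substrate + partner → second product (k = 0.406 M⁻¹ s⁻¹)
    partner → decomposed reagent (k = 0.00393 s⁻¹)
    target ⇌ isomer of the product (K = 0.119, k = 0.00403 s⁻¹)

In the flask, the step to target had 98 % of its turnover up to 50 min behind it at 25.0 min. At 50.0 min, 0.0547 % of the partner and 59.9 % of the starting material remained free. Taken from the result, partner yield is 52.3 %, and the gain after teal, counted against the added dose, is 53.4 % of that dose. For the neighbour flask with 2.00 equiv of partner, the first yield gives 105 % of the charge, more than the starting material charged. That neighbour flask ends with 82.3 % target and 5.58 % starting material.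

The earlier runs and the new flask were generated by integration with constants of no real substance; scatter was added.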